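The runs were generated by integration with constants of no real substance, noise included.

I began with an easy step: one logarithm on one reading of the north run.

| flask | E | J | temperature | remark | time |
|---|---|---|---|---|---|
| north | 0.086 M | 2.9 mM | −10 °C | run made earlier |  |
| south-west | 0.086 M | 4.6 mM | 23 °C | run made earlier |  |
| east | 0.17 M | 2.1 mM | −10 °C | run made earlier |  |
| violet | 0.086 M | 2.1 mM | 35 °C |  | 8.0 d |
| blue | 0.086 M | 2.1 mM | −25 °C |  | 8.0 d |
| ochre | 0.086 M | 2.1 mM | 15 °C |  | 8.0 d |
| grey | 0.086 M | 2.1 mM | −5 °C |  | 8.0 d |

- the flask that comes out highest in amount of X, in percent of the E charged, or "all alike" when all lie within 1.5 percentage points (violet / blue / ochre / grey / all alike)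
- X at the end, in percent of the E charged, violet
- X at the end, in percent of the E charged, blue
- X at the end, in percent of the E charged, ochre
- X at the end, in percent of the E charged, grey

- percent here means E units held: one L counts as two
- on the list of suspects stand: 2 E -> L; E + J <-> J + X

| run | time / d | X / % |
|---|---|---|
| north | 4.00 | 36.6 |
| north | 6.00 | 48.0 |
| north | 10.0 | 63.4 |
| north | 15.0 | 73.6 |
| north | 30.0 | 84.4 |
| north | 50.0 | 86.0 |
| south-west | 1.67 | 67.2 |
| south-west | 3.00 | 66.7 |
| south-west | 5.00 | 66.9 |
| south-west | 8.00 | 64.8 |
| south-west | 10.0 | 63.6 |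
| east | 4.00 | 26.7 |
| east | 8.00 | 41.5 |
| east | 12.0 | 50.8 |
| east | 25.0 | 65.8 |
| east | 50.0 | 70.8 |

(scatter of a reading: 0.5 percentage points)

Far below its plateau, the suspect E + J <-> J + X should turn E into X in a pseudo-first-order way, with J unchanged. The logarithm of the share not yet X, its sign turned, should then grow in step with cJ times time. North's top row, 36.6% at 4.00 d with 2.9 mM of J, gave 0.0393 /mM/d. I call this number, that logarithm divided by cJ times time, the J-clock.

Down the north column it sank: the row at 10.0 d read 0.0347 /mM/d, and X levelled near 86.0%. So I read the clock from top rows. East's top row read 0.0370 /mM/d, a ratio of 1.06 to north, although J differed by a factor 1.38 and E by 1.98. South-west gave no clock, for it stood at 67.2% in its top row and sank to 63.6%.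

For blue, with 2.1 mM of J over 8.0 d, the clock as read at −10 °C gave 48.3%. I committed to blue lying below that, since blue is colder. The earlier runs stood at −10 °C and 23 °C, and I put no figure on that slowing.

The forecast named ochre highest, with violet 45.5%, blue 22%, ochre 69% and grey 54.5%, and it wrote: “Blue is kinetically limited.” By my own inversion, its blue value means a clock of 0.0148 /mM/d, which is north's slowed by a factor 2.66, or 0.424 of a power of ten.

The flasks put ochre highest: violet 17.6%, blue 16.4%, ochre 63.4%, grey 56.1%.

    2 E → L (k = 1.18 /M/h, Ea = 72.0 kJ/mol)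
    E + J ⇌ J + X (K = 2.66, k = 46.2 /M/h, Ea = 49.0 kJ/mol, ΔH = −82.0 kJ/mol)
    (constants at 35 °C)

In blue, 80.1% of the E still stood at 8.00 d, with 3.52% as L. Blue's 16.4% reads as a clock of 0.0106 /mM/d, north's slowed by a factor 3.71, or 0.569 of a power of ten. Put on the neighbour of blue charged with 5.30 mM of J, that clock reckons 36.2%, and that neighbour stood at 36.3%.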